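The numbering is that of eudesmane (ring A: C1-C5 and C10; ring B: C5-C10). The enabling feature is the cis fusion in which quaternary C10 sits beside C5-H, with C4 and C7 one bond further out. These atoms are the imprint of a bicyclo[2.2.2]octene with bridgeheads C5 and C8 and bridges C4-C3, C6-C7 and C9=C10.
First retrosynthetic cuts: O2'-H is silylated and both aryl-allyl bonds go back to aryl bromides. A carbonyl is restored at C3 and a C8=C9 alkene in ring B. C1-C10 is then cut while C3-C8 is re-formed (retro oxy-Cope).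
Further cuts: C2-C3 (vinyl Grignard), both C11-CH3 bonds (MeMgBr on a C7 ester), and O4-C1' plus the diaryl ether bond (two SNAr reactions on a difluorobenzaldehyde whose formyl carbon is later exchanged for O2'). The last cuts are C5-C6 and C7-C8 (Diels-Alder).
Forward: dearomatised 2,4-dimethylphenol and an acrylate give the bridged bicycle, and both arenes are hung on O4. The [3,3] shift then closes ring A and releases ring B as the cis-decalin. Removal of O3, allylation and desilylation finish the route.
Relative stereochemistry: C4, C5 and C7 come from the cycloaddition (dienophile on the acetoxy face, ester endo). The sacrificial C3 centre comes from Grignard attack on the alkene-bridge face, and C10 from the suprafacial shift inside the rigid cage.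
Absolute configuration comes from (-)-menthol. The menthyl ester adducts of the two dienone enantiomers are diastereomers and the right one is isolated. Menthol leaves without an extra step when MeMgBr builds C11.

Key step: step 11

Remark: the target SMILES is read as (4R,5S,7R,10R), with H5, C10-CH3, C4-CH3 and the C7 side chain on one face and O4 on the other; CIP letters at C4, C7 and C10 change along the route only because substituent ranks change.
Abbreviations: Men = (1R,2S,5R)-menthyl. Ar1 = 5-bromo-3-(4-bromophenoxy)-2-(triisopropylsilyloxy)phenyl. Ar2 = 5-allyl-3-(4-allylphenoxy)-2-(triisopropylsilyloxy)phenyl. In the bicyclo[2.2.2]oct-5-ene-2-carboxylate names, locants 1 to 8 are eudesmane C8, C7, C6, C5, C10, C9, C3, C4. The Why lines use eudesmane locants.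

Step 1
Reactants: 1 2,4-dimethylphenol
Product: 2 (±)-6-acetoxy-4,6-dimethylcyclohexa-2,4-dien-1-one (racemate)
Conditions: Pb(OAc)4, AcOH, rt
Reagents that add atoms: lead tetraacetate, CC(=O)O[Pb](OC(C)=O)(OC(C)=O)OC(C)=O
Why: Wessely oxidation, in which lead-bound acetate is delivered to the methyl-bearing ortho carbon of the phenol, should give the linearly conjugated dienone with the future C4 as a racemic quaternary centre, and the acetate is slow to dimerise, unlike a free o-quinol.

Step 2
Reactants: 3 (-)-menthol; 4 acryloyl chloride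
Product: 5 (1R,2S,5R)-menthyl acrylate
Conditions: Et3N, CH2Cl2, 0 °C to rt
Reagents that add atoms: none
Why: O-acylation of a secondary alcohol with an acid chloride, which leaves the three menthol stereocentres untouched and provides a dienophile whose alkoxy group serves as the resolving handle.

Step 3
Reactants: 2 (±)-6-acetoxy-4,6-dimethylcyclohexa-2,4-dien-1-one; 5 (1R,2S,5R)-menthyl acrylate
Product: 6 Men (1S,2S,4S,8S)-8-acetoxy-5,8-dimethyl-7-oxobicyclo[2.2.2]oct-5-ene-2-carboxylate (ester endo = syn to C5=C6; acetoxy syn to the C2-C3 bridge)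
Conditions: toluene, BHT (cat.), 100 °C; chromatography, then crystallisation
Reagents that add atoms: none
Why: Thermal Diels-Alder reaction of a 6-acetoxycyclohexa-2,4-dienone, in which the acrylate CH2 bonds to C5 and the ester-bearing CH to C8 (ortho rule of the dienone, reinforced by the C10 methyl), the dienophile comes in on the acetoxy face with the ester endo so that C4, C5, C7 and C8 are set relative to one another, and each enantiomer of 2 ends up in a different menthyl ester diastereomer, so that the adduct 6 of (S)-2 can be isolated pure and its absolute configuration read against the menthyl group by single-crystal diffraction.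

Step 4
Reactants: 6 acetoxy ketone menthyl ester
Product: 7 Men (1S,2S,4S,8S)-8-hydroxy-5,8-dimethyl-7-oxobicyclo[2.2.2]oct-5-ene-2-carboxylate (ketol)
Conditions: K2CO3 (0.2 equiv), MeOH, 0 °C to rt
Reagents that add atoms: none
Why: Carbonate-mediated methanolysis (transesterification) of an acetate that is activated by the neighbouring ketone, while the hindered menthyl ester and C7-H are left alone under these mild conditions and the C4-O bond, hence the configuration, is not touched.

Step 5
Reactants: 8 4-bromo-2,6-difluorobenzaldehyde; 9 4-bromophenol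
Product: 10 4-bromo-2-(4-bromophenoxy)-6-fluorobenzaldehyde
Conditions: K2CO3, DMF, rt
Reagents that add atoms: none
Why: Nucleophilic aromatic substitution (SNAr) ortho to the formyl group, kept at monosubstitution by stoichiometry and by the lower electrophilicity of the aryloxy product.

Step 6
Reactants: 7 ketol menthyl ester; 10 4-bromo-2-(4-bromophenoxy)-6-fluorobenzaldehyde
Product: 12 Men (1S,2S,4S,8S)-8-[5-bromo-3-(4-bromophenoxy)-2-formylphenoxy]-5,8-dimethyl-7-oxobicyclo[2.2.2]oct-5-ene-2-carboxylate, via potassium alkoxide 11 (not isolated)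
Conditions: KN(SiMe3)2 (1.0 equiv), THF, -78 °C; then 10, -78 °C to rt
Reagents that add atoms: none
Why: SNAr of a tertiary potassium alkoxide on an ortho-fluorobenzaldehyde, a known way to hindered alkyl aryl ethers, which should be clean here because the C3 ketone cannot enolise (quaternary C4, bridgehead C8), one equivalent of base meets only O4-H, and the C4-O bond stays intact so that C4 keeps its configuration.

Step 7
Reactants: 12 aryl ether aldehyde
Product: 14 Men (1S,2S,4S,8S)-8-[5-bromo-3-(4-bromophenoxy)-2-hydroxyphenoxy]-5,8-dimethyl-7-oxobicyclo[2.2.2]oct-5-ene-2-carboxylate, via aryl formate 13 (not isolated)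
Conditions: 30% aq. H2O2, H2SO4 (cat.), MeOH/THF, rt
Reagents that add atoms: hydrogen peroxide, OO
Why: Acid-catalysed Dakin oxidation (Baeyer-Villiger-type migration of the electron-rich aryl group to peroxide oxygen, then methanolysis of the formate), chosen because H2O2 in acidic methanol attacks only the carbonyl group most open to addition and does not epoxidise C9=C10 as a peracid would, while the adjacent C3 carbonyl suppresses acid ionisation of the tertiary C4-OAr bond.

Step 8
Reactants: 14 phenol
Product: 15 Men (1S,2S,4S,8S)-8-(Ar1O)-5,8-dimethyl-7-oxobicyclo[2.2.2]oct-5-ene-2-carboxylate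
Conditions: iPr3SiOTf, 2,6-lutidine, CH2Cl2, 0 °C to rt
Reagents that add atoms: triisopropylsilyl triflate, CC(C)[Si](OS(=O)(=O)C(F)(F)F)(C(C)C)C(C)C
Why: Silylation of the phenol with a silyl triflate and a hindered pyridine base; any reversible hemiketal closure of O2'-H onto the C3 ketone is drained through the open form because the phenol is the more acidic and less hindered hydroxyl, and the resulting ether tolerates Grignard, hydride and radical reagents, is too bulky for easy O-to-O transfer and leaves with fluoride at the end.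

Step 9
Reactants: 15 silyl-protected ketone
Product: 16 Men (1S,2S,4S,7R,8S)-8-(Ar1O)-7-ethenyl-7-hydroxy-5,8-dimethylbicyclo[2.2.2]oct-5-ene-2-carboxylate (vinyl syn to C5=C6)
Conditions: CH2=CHMgBr, THF, -78 °C; then H2O
Reagents that add atoms: vinylmagnesium bromide, C=C[Mg]Br
Why: Grignard 1,2-addition to the strained, inductively activated and non-enolisable ketone, which outruns attack on the hindered menthyl ester at low temperature and takes place from the face flanked by the flat C9=C10 bridge and the C4 methyl (the other face is screened by the C6-C7 bridge and the aryloxy group), so that C3 is set with the vinyl group syn to the alkene bridge.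

Step 10
Reactants: 16 vinyl carbinol menthyl ester
Product: 18 (1S,2R,3S,4S,7S)-3-(Ar1O)-2-ethenyl-7-(2-hydroxypropan-2-yl)-3,5-dimethylbicyclo[2.2.2]oct-5-en-2-ol (eudesmane locants 3R,4S,5S,7S,8S), via methyl ketone 17 (not isolated)
Conditions: MeMgBr (6 equiv), THF, 0 to 40 °C; then H2O
Reagents that add atoms: methylmagnesium bromide, C[Mg]Br
Why: Twofold Grignard addition to an ester by way of the methyl ketone, which builds the C11 carbinol, expels the auxiliary as mentholate, leaves the aryl bromides alone (no halogen-metal exchange with MeMgBr) and does not trigger the rearrangement because the magnesium alkoxide at C3 is tightly ion-paired.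

Step 11
Reactants: 18 2-vinylbicyclo[2.2.2]oct-5-en-2-ol with the C4 aryl ether and the C7 hydroxyisopropyl group
Product: 21 (4S,5S,7S,10R)-4-(Ar1O)-11-hydroxy-cis-eudesm-8-en-3-one (cis-octalone; H5 and C10-CH3 on the same face), via dipotassium dialkoxide 19 (not isolated), via dipotassium enolate 20 (not isolated)
Conditions: KH (3 equiv), 18-crown-6 (3 equiv), THF, 0 °C to rt; then AcOH, -78 °C
Reagents that add atoms: none
Why: KH turns both tertiary alcohols into potassium alkoxides, and the crown-separated C3 alkoxide weakens the adjacent C3-C8 bond so that the 1,5-diene C1=C2-C3-C8-C9=C10 undergoes a concerted [3,3] shift in which C3-C8 breaks, C1-C10 forms and the C2=C3 enolate and the C8=C9 alkene appear. The reaction type is the anionic oxy-Cope rearrangement, which is established for 2-vinylbicyclo[2.2.2]oct-5-en-2-ols, also for those with an oxygenated quaternary carbon next to the carbinol and a methyl group on the accepting alkene carbon, and gives cis-fused octalones. The new C1-C10 bond completes ring A (C1, C2, C3, C4, C5, C10) as a six-membered carbocycle in a pericyclic closure through the boat-like six-centre array that the cage enforces, and the loss of C3-C8 leaves C5-C6-C7-C8=C9-C10 as ring B. C10 is the only new stereocentre and is fixed by the cage, since C1 can reach C10 only on the face turned toward the C3-C4 bridge, so that the two ring A bonds at C5 and C10 lie on the same side of ring B and the angular methyl shares a face with H5, while C4, C5 and C7 are carried over unchanged. The step needs the [3,3] path to win over a [1,3] shift and over bond cleavage without recombination, which is secured by the vinyl group lying syn to the C9=C10 bridge (step 9) and by the strain released from the bridged skeleton; the C11 alkoxide is a spectator that is not homoallylic before the shift, and the bulky iPr3Si group resists transfer to the hindered alkoxides. The enolate carries no leaving group in the beta position and can be protonated only at C2, so the cold acetic acid quench should give ketone 21 with all four target stereocentres in place.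

Step 12
Reactants: 21 cis-octalone
Product: 22 (4S,5S,7R,10S)-4-(Ar1O)-11-hydroxy-cis-eudesman-3-one
Conditions: KO2CN=NCO2K (excess, in portions), AcOH, MeOH/THF, 0 °C to rt
Reagents that add atoms: none
Why: Diimide reduction, a concerted syn transfer of two hydrogens to the only alkene present, which spares the aryl bromides, the ketone and the silyl ether and, unlike metal-catalysed hydrogenation, cannot move the double bond toward C7 and so cannot erode that allylic stereocentre.

Step 13
Reactants: 22 saturated dibromo ketone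
Product: 23 (4S,5S,7R,10S)-4-(Ar2O)-11-hydroxy-cis-eudesman-3-one
Conditions: CH2=CHCH2SnBu3 (3 equiv), Pd(PPh3)4 (10 mol %), toluene, 110 °C
Reagents that add atoms: allyltributylstannane, C=CC[Sn](CCCC)(CCCC)CCCC
Why: Twofold Stille coupling of aryl bromides with an allylstannane under neutral conditions, placed after the diimide step (which would saturate allyl groups) and before the tin hydride step (which would reduce C-Br bonds).

Step 14
Reactants: 23 bis-allyl ketone
Product: 24 (4S,5S,7R,10S)-4-(Ar2O)-cis-eudesmane-3,11-diol (C3 epimers; not separated)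
Conditions: NaBH4, MeOH/THF, 0 °C
Reagents that add atoms: none
Why: Borohydride reduction of the ketone, open to hydride from the C2 side, in which the new C3 carbinol centre needs no control because it is erased in step 16.

Step 15
Reactants: 24 C3 alcohol
Product: 25 O-[(4S,5S,7R,10S)-4-(Ar2O)-11-hydroxy-cis-eudesman-3-yl] 1H-imidazole-1-carbothioate (C3 epimers)
Conditions: (imidazol-1-yl)2C=S, DMAP (cat.), toluene, 90 °C
Reagents that add atoms: 1,1'-thiocarbonyldiimidazole, S=C(n1ccnc1)n1ccnc1
Why: Thioacylation with thiocarbonyldiimidazole under neutral conditions, which reaches the secondary C3-OH but not the tertiary C11-OH and avoids the strong base of xanthate formation.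

Step 16
Reactants: 25 imidazolyl thiocarbonate
Product: 26 (4R,5S,7R,10R)-4-(Ar2O)-cis-eudesman-11-ol
Conditions: Bu3SnH (5 equiv, one portion), AIBN (cat.), toluene, 110 °C
Reagents that add atoms: none
Why: Barton-McCombie deoxygenation, in which the stannyl radical adds to C=S, the C3-O bond breaks and the secondary C3 radical is quenched by concentrated Bu3SnH faster than it can lose the neighbouring aryloxy group, isolated terminal alkenes being tolerated in this radical chain.

Step 17
Reactants: 26 silyl-protected target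
Product: 27 target CNP0254037.2: (4R,5S,7R,10R)-4-[5-allyl-3-(4-allylphenoxy)-2-hydroxyphenoxy]-cis-eudesman-11-ol
Conditions: Bu4NF, AcOH, THF, 0 °C
Reagents that add atoms: none
Why: Fluoride-induced cleavage of the aryl silyl ether, buffered with acetic acid so that the allyl groups do not drift into conjugation, with the tertiary alcohol and the tertiary alkyl aryl ether inert.

Compound list
1 | 2,4-dimethylphenol | Cc1ccc(O)c(C)c1 | starting material
2 | (±)-6-acetoxy-4,6-dimethylcyclohexa-2,4-dien-1-one (racemate) | CC(=O)OC1(C)C=C(C)C=CC1=O | intermediate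
3 | (-)-menthol, (1R,2S,5R) | CC(C)[C@@H]1CC[C@@H](C)C[C@H]1O | starting material
4 | acryloyl chloride | C=CC(=O)Cl | starting material
5 | (1R,2S,5R)-menthyl acrylate | C=CC(=O)O[C@@H]1C[C@H](C)CC[C@H]1C(C)C | intermediate
6 | Men (1S,2S,4S,8S)-8-acetoxy-5,8-dimethyl-7-oxobicyclo[2.2.2]oct-5-ene-2-carboxylate | CC(=O)O[C@@]1(C)[C@H]2C[C@H](C(=O)O[C@@H]3C[C@H](C)CC[C@H]3C(C)C)[C@H](C=C2C)C1=O | intermediate
7 | Men (1S,2S,4S,8S)-8-hydroxy-5,8-dimethyl-7-oxobicyclo[2.2.2]oct-5-ene-2-carboxylate | O[C@@]1(C)[C@H]2C[C@H](C(=O)O[C@@H]3C[C@H](C)CC[C@H]3C(C)C)[C@H](C=C2C)C1=O | intermediate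
8 | 4-bromo-2,6-difluorobenzaldehyde | O=Cc1c(F)cc(Br)cc1F | starting material
9 | 4-bromophenol | Oc1ccc(Br)cc1 | starting material
10 | 4-bromo-2-(4-bromophenoxy)-6-fluorobenzaldehyde | O=Cc1c(F)cc(Br)cc1Oc1ccc(Br)cc1 | intermediate
11 | potassium alkoxide of 7 (not isolated) | [K+].[O-][C@@]1(C)[C@H]2C[C@H](C(=O)O[C@@H]3C[C@H](C)CC[C@H]3C(C)C)[C@H](C=C2C)C1=O | intermediate
12 | Men (1S,2S,4S,8S)-8-[5-bromo-3-(4-bromophenoxy)-2-formylphenoxy]-5,8-dimethyl-7-oxobicyclo[2.2.2]oct-5-ene-2-carboxylate | O=Cc1c(Oc2ccc(Br)cc2)cc(Br)cc1O[C@@]1(C)[C@H]2C[C@H](C(=O)O[C@@H]3C[C@H](C)CC[C@H]3C(C)C)[C@H](C=C2C)C1=O | intermediate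
13 | aryl formate, as 12 with OCHO in place of CHO (not isolated) | O=COc1c(Oc2ccc(Br)cc2)cc(Br)cc1O[C@@]1(C)[C@H]2C[C@H](C(=O)O[C@@H]3C[C@H](C)CC[C@H]3C(C)C)[C@H](C=C2C)C1=O | intermediate
14 | Men (1S,2S,4S,8S)-8-[5-bromo-3-(4-bromophenoxy)-2-hydroxyphenoxy]-5,8-dimethyl-7-oxobicyclo[2.2.2]oct-5-ene-2-carboxylate | Oc1c(Oc2ccc(Br)cc2)cc(Br)cc1O[C@@]1(C)[C@H]2C[C@H](C(=O)O[C@@H]3C[C@H](C)CC[C@H]3C(C)C)[C@H](C=C2C)C1=O | intermediate
15 | Men (1S,2S,4S,8S)-8-(Ar1O)-5,8-dimethyl-7-oxobicyclo[2.2.2]oct-5-ene-2-carboxylate | CC(C)[Si](Oc1c(Oc2ccc(Br)cc2)cc(Br)cc1O[C@@]1(C)[C@H]2C[C@H](C(=O)O[C@@H]3C[C@H](C)CC[C@H]3C(C)C)[C@H](C=C2C)C1=O)(C(C)C)C(C)C | intermediate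
16 | Men (1S,2S,4S,7R,8S)-8-(Ar1O)-7-ethenyl-7-hydroxy-5,8-dimethylbicyclo[2.2.2]oct-5-ene-2-carboxylate | CC(C)[Si](Oc1c(Oc2ccc(Br)cc2)cc(Br)cc1O[C@@]1(C)[C@H]2C[C@H](C(=O)O[C@@H]3C[C@H](C)CC[C@H]3C(C)C)[C@H](C=C2C)[C@]1(O)C=C)(C(C)C)C(C)C | intermediate
17 | methyl ketone, as 16 with COCH3 in place of CO2Men (not isolated) | CC(C)[Si](Oc1c(Oc2ccc(Br)cc2)cc(Br)cc1O[C@@]1(C)[C@H]2C[C@H](C(C)=O)[C@H](C=C2C)[C@]1(O)C=C)(C(C)C)C(C)C | intermediate
18 | (1S,2R,3S,4S,7S)-3-(Ar1O)-2-ethenyl-7-(2-hydroxypropan-2-yl)-3,5-dimethylbicyclo[2.2.2]oct-5-en-2-ol (key-step precursor) | CC(C)[Si](Oc1c(Oc2ccc(Br)cc2)cc(Br)cc1O[C@@]1(C)[C@H]2C[C@H](C(C)(C)O)[C@H](C=C2C)[C@]1(O)C=C)(C(C)C)C(C)C | intermediate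
19 | dipotassium C3,C11-dialkoxide of 18 (not isolated) | [K+].[K+].CC(C)[Si](Oc1c(Oc2ccc(Br)cc2)cc(Br)cc1O[C@@]1(C)[C@H]2C[C@H](C(C)(C)[O-])[C@H](C=C2C)[C@]1([O-])C=C)(C(C)C)C(C)C | intermediate
20 | dipotassium C2=C3 enolate and C11 alkoxide of 21 (not isolated) | [K+].[K+].CC(C)[Si](Oc1c(Oc2ccc(Br)cc2)cc(Br)cc1O[C@]1(C)C([O-])=CC[C@]2(C)C=C[C@@H](C(C)(C)[O-])C[C@@H]21)(C(C)C)C(C)C | intermediate
21 | (4S,5S,7S,10R)-4-(Ar1O)-11-hydroxy-cis-eudesm-8-en-3-one (key-step product) | CC(C)[Si](Oc1c(Oc2ccc(Br)cc2)cc(Br)cc1O[C@]1(C)C(=O)CC[C@]2(C)C=C[C@@H](C(C)(C)O)C[C@@H]21)(C(C)C)C(C)C | intermediate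
22 | (4S,5S,7R,10S)-4-(Ar1O)-11-hydroxy-cis-eudesman-3-one | CC(C)[Si](Oc1c(Oc2ccc(Br)cc2)cc(Br)cc1O[C@]1(C)C(=O)CC[C@]2(C)CC[C@@H](C(C)(C)O)C[C@@H]21)(C(C)C)C(C)C | intermediate
23 | (4S,5S,7R,10S)-4-(Ar2O)-11-hydroxy-cis-eudesman-3-one | C=CCc1ccc(Oc2cc(CC=C)cc(O[C@]3(C)C(=O)CC[C@]4(C)CC[C@@H](C(C)(C)O)C[C@@H]43)c2O[Si](C(C)C)(C(C)C)C(C)C)cc1 | intermediate
24 | (4S,5S,7R,10S)-4-(Ar2O)-cis-eudesmane-3,11-diol, C3 epimers | C=CCc1ccc(Oc2cc(CC=C)cc(O[C@]3(C)C(O)CC[C@]4(C)CC[C@@H](C(C)(C)O)C[C@@H]43)c2O[Si](C(C)C)(C(C)C)C(C)C)cc1 | intermediate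
25 | C3 O-(imidazol-1-ylthiocarbonyl) derivative of 24, C3 epimers | C=CCc1ccc(Oc2cc(CC=C)cc(O[C@]3(C)C(OC(=S)n5ccnc5)CC[C@]4(C)CC[C@@H](C(C)(C)O)C[C@@H]43)c2O[Si](C(C)C)(C(C)C)C(C)C)cc1 | intermediate
26 | (4R,5S,7R,10R)-4-(Ar2O)-cis-eudesman-11-ol | C=CCc1ccc(Oc2cc(CC=C)cc(O[C@]3(C)CCC[C@]4(C)CC[C@@H](C(C)(C)O)C[C@@H]43)c2O[Si](C(C)C)(C(C)C)C(C)C)cc1 | intermediate
27 | CNP0254037.2, (4R,5S,7R,10R)-4-[5-allyl-3-(4-allylphenoxy)-2-hydroxyphenoxy]-cis-eudesman-11-ol | C=CCc1ccc(Oc2cc(CC=C)cc(O[C@]3(C)CCC[C@]4(C)CC[C@@H](C(C)(C)O)C[C@@H]43)c2O)cc1 | target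

Total step count: 17. Longest linear sequence: 15 steps from 2,4-dimethylphenol (steps 1, 3, 4 and 6 to 17).

Steps most likely to fail

Step 6.
- What may go wrong: attack of the hindered tertiary alkoxide on the fluoroarene may be too slow. Reversible addition to the formyl group, hydride transfer between aldehyde molecules or ketol rearrangement of the alkoxide could then take over.
- Fallback: the order of the two C-O bond formations is reversed, so that the difficult substitution meets the cheaper and more electrophilic arene in large excess.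
- Route: setting out from 7, the alkoxide 11 is treated with several equivalents of 8 (KN(SiMe3)2, THF, -78 °C to rt). This gives the fluoro aldehyde F1. Its remaining fluoride is then displaced by the unhindered phenoxide of 9 (K2CO3, DMF, 80 °C), which comes back to the route at 12.

Step 11.
- What may go wrong: transfer of the silyl group from O2' to an alkoxide, cleavage of C3-C8 without recombination, or breakdown of the dianion may compete with the sigmatropic shift.
- Fallback: the same [3,3] reorganisation is run without any anion, as a thermal siloxy-Cope rearrangement.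
- Route: setting out from 18, Me3SiOTf and 2,6-lutidine (CH2Cl2, 0 °C) give the bis(trimethylsilyl) ether F2. Heating in o-dichlorobenzene at about 200 °C in base-washed glass gives the trimethylsilyl enol ether F3. Citric acid in THF/H2O then removes both Me3Si groups while the aryl iPr3Si ether stays, which comes back to the route at 21.

Step 16.
- What may go wrong: the C3 radical may lose the neighbouring aryloxy group by beta scission, or the chain carriers may attack the allyl groups. Either would erode the deoxygenation.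
- Fallback: O3 is removed by ionic chemistry before the allyl groups are present.
- Route: setting out from 22, NaBH4 (MeOH/THF, 0 °C) gives the C3 alcohol F4. MsCl and Et3N (CH2Cl2, 0 °C) convert only the secondary hydroxyl into the mesylate F5. DBU in toluene at 110 °C effects E2 elimination toward C2, the only carbon with beta hydrogens, to give the C2=C3 alkene F6. Diimide (KO2CN=NCO2K, AcOH, MeOH/THF) saturates it to the dibromide F7. The twofold Stille allylation under the conditions of step 13 comes back to the route at 26.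

Further compounds
F1 | step 6 | Men (1S,2S,4S,8S)-8-(5-bromo-3-fluoro-2-formylphenoxy)-5,8-dimethyl-7-oxobicyclo[2.2.2]oct-5-ene-2-carboxylate | O=Cc1c(F)cc(Br)cc1O[C@@]1(C)[C@H]2C[C@H](C(=O)O[C@@H]3C[C@H](C)CC[C@H]3C(C)C)[C@H](C=C2C)C1=O
F2 | step 11 | C3,C11-bis(trimethylsilyl) ether of 18 | CC(C)[Si](Oc1c(Oc2ccc(Br)cc2)cc(Br)cc1O[C@@]1(C)[C@H]2C[C@H](C(C)(C)O[Si](C)(C)C)[C@H](C=C2C)[C@]1(O[Si](C)(C)C)C=C)(C(C)C)C(C)C
F3 | step 11 | C2=C3 trimethylsilyl enol ether and C11 trimethylsilyl ether of 21 | CC(C)[Si](Oc1c(Oc2ccc(Br)cc2)cc(Br)cc1O[C@]1(C)C(O[Si](C)(C)C)=CC[C@]2(C)C=C[C@@H](C(C)(C)O[Si](C)(C)C)C[C@@H]21)(C(C)C)C(C)C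
F4 | step 16 | 4-(Ar1O)-cis-eudesmane-3,11-diol, C3 epimers, other centres as in 22 | CC(C)[Si](Oc1c(Oc2ccc(Br)cc2)cc(Br)cc1O[C@]1(C)C(O)CC[C@]2(C)CC[C@@H](C(C)(C)O)C[C@@H]21)(C(C)C)C(C)C
F5 | step 16 | C3 methanesulfonate of F4 | CC(C)[Si](Oc1c(Oc2ccc(Br)cc2)cc(Br)cc1O[C@]1(C)C(OS(C)(=O)=O)CC[C@]2(C)CC[C@@H](C(C)(C)O)C[C@@H]21)(C(C)C)C(C)C
F6 | step 16 | 4-(Ar1O)-cis-eudesm-2-en-11-ol, centres as in 26 | CC(C)[Si](Oc1c(Oc2ccc(Br)cc2)cc(Br)cc1O[C@]1(C)C=CC[C@]2(C)CC[C@@H](C(C)(C)O)C[C@@H]21)(C(C)C)C(C)C
F7 | step 16 | (4R,5S,7R,10R)-4-(Ar1O)-cis-eudesman-11-ol | CC(C)[Si](Oc1c(Oc2ccc(Br)cc2)cc(Br)cc1O[C@]1(C)CCC[C@]2(C)CC[C@@H](C(C)(C)O)C[C@@H]21)(C(C)C)C(C)C
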